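In this closed, stirred vessel open intermediate has two exits: to target with partner on the second catalyst, and to trapped intermediate with capture agent. Each exit is first order in c(open intermediate), and the second catalyst comes back unchanged. So at a fixed loading of it, the logarithms of the fractions left of partner and of capture agent fall in constant proportion, whatever c(open intermediate) does.

all flasks: second catalyst 0.05 mol%

|  | substrate | partner | capture agent | free catalyst | remark | time |
|---|---|---|---|---|---|---|
| elm | 1 M | 1.5 equiv | 0.10 M | 0.25 mol% | run made earlier |  |
| maple | 1 M | 1.5 equiv | 0.10 M | 0.38 mol% | run made earlier |  |
| flask | 1.0 M | 1.50 equiv | 0.100 M | 0.5 mol% |  | 15 d |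

- elm (time / d: target / %, trapped intermediate / %): 5.00: 87.7, 6.4; 10.0: 92.7, 7.3; 15.0: 93.3, 6.6; 20.0: 93.4, 6.8
- maple (time / d: target / %, trapped intermediate / %): 5.00: 90.2, 6.8; 10.0: 93.2, 6.7; 15.0: 92.8, 7.7; 20.0: 92.8, 6.8

(standard deviation of a reading: 0.5 percentage points)

- what may be going on: open intermediate + capture agent -> trapped intermediate; substrate + free catalyst <-> free catalyst + open intermediate; partner + second catalyst + open intermediate -> second catalyst + target

- ratio of target to trapped intermediate at 5.0 h
- ratio of target to trapped intermediate at 15 d

The last readings give this proportion as 0.855 in elm and 0.846 in maple. We carry their mean 0.851, the split number or selectivity factor: ln(fraction of partner left) over ln(fraction of capture agent left). Free catalyst does not enter it, and the flask has the second-catalyst loading of both runs. At the start of the flask, target over trapped intermediate is therefore the split number times c(partner)/c(capture agent), which we reckon as 12.8 and take for 5.0 h.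

Now the opposite outcome: trapped intermediate reaching 10.0% of the substrate, with no capture agent left. By the rule, the fraction of partner left must then reach zero too. But the substrate of the flask, if every bit of it became target, would take partner down to 33.3%, a third, and not to zero. By our reckoning that floor gives trapped intermediate 7.25%. Putting the target this leaves back into the partner balance gives 6.78%, hence a final ratio of 13.8.

The forecast, “The free catalyst therefore sets the speed, not the split”, gave 12.8 and 13.5, its end figure a little below ours. The flask gives 12.5 and 13.5.

    open intermediate + capture agent → trapped intermediate (k = 3.03 × 10⁻⁵ L mol⁻¹ s⁻¹)
    substrate + free catalyst ⇌ free catalyst + open intermediate (K = 1.90, k = 0.00393 L mol⁻¹ s⁻¹)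
    partner + second catalyst + open intermediate → second catalyst + target (k = 0.0504 L² mol⁻² s⁻¹)

The flask ends with 38% of its partner and 31% of its capture agent, a split number of 0.826. The falling fraction of capture agent contributes to its ratio: the same flask with that supply held constant stands at 8.22 instead of 13.5 at 15.0 d. The neighbour with 0.2 mol% of second catalyst has the split number multiplied by 4.00, so its 73% of capture agent left implies 34.3% of partner left. That neighbour holds 35% of its partner, at a ratio of 36.1.

The earlier runs and the new flask were generated by integration from invented constants; the scatter is artificial.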